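**Retrosynthetic overview** (azulene numbering: C1 CH–O‑angelate, C2 CH2, C3 C(OH)iPr, C3a ring‑fusion CH, C4 CH–O‑aroyl, C5, C6(Me)=C7, C8, C8a ring‑fusion C–Me)
1. The two esters go on last: C4 4‑hydroxybenzoate (allyl‑protected), C1 angelate, on a core whose C1 alcohol comes from the C1 ketone 22.
2. Key disconnection: in the five‑membered ring the oxygens on C1 and C3 flank the C2 methylene, so this ring is a 3‑oxycyclopentanone, the (3+2) adduct of a 2‑oxyallyl cation (C8a–C1–C2) and an enol ether (C3a=C3–O). The C3a–C8a bond of that union is the ring‑fusion bond shared with the seven‑membered ring, so tethering the partners through C4–C5–C6=C7–C8 (the (Z)‑alkene of the cycloheptene) lets one step close the seven‑membered ring (C3a–C8a) and then the five‑membered ring (C2–C3) from an open chain.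
3. The open‑chain precursor 19 (allylic sulfone plus two silyl enol ethers) comes from alkylation of 3‑(phenylsulfonyl)butan‑2‑one (C8a, its methyl, C1, C2) with a (Z)‑allylic bromide (C3–C8 and the isopropyl group).
4. The bromide comes from copper‑catalysed opening of ethyl (R)‑oxiranylacetate by a (Z)‑alkenyl Grignard reagent made from but‑2‑yn‑1‑ol; the epoxide supplies the C4 stereocentre, which then controls C3a, C8a, C3 and C1.

Key step: step 12

Remark: the azulene numbering of the target is used for all intermediates; the sulfonyl‑bearing carbon of 18 and 19 is a mixture of epimers, which does not matter because it becomes planar in step 12.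

**Step 1**
Reactants: 1 but‑2‑yn‑1‑ol
Product: 3 (Z)‑3‑iodobut‑2‑en‑1‑ol, via cyclic alkenylalanate 2 (not isolated)
Conditions: NaAlH2(OCH2CH2OCH3)2, THF, 0 to 25 °C; then I2, −78 °C
Reagents that add atoms: iodine, II
Why: hydroxyl‑directed trans‑hydroalumination of the propargylic alcohol places aluminium on C3 cis to the CH2O group, and iodinolysis of the C–Al bond with retention should give the (Z)‑iodoalkene (hydroalumination–iodination).

**Step 2**
Reactants: 3 (Z)‑3‑iodobut‑2‑en‑1‑ol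
Product: 4 tert‑butyl{[(2Z)‑3‑iodobut‑2‑en‑1‑yl]oxy}dimethylsilane
Conditions: t‑BuMe2SiCl, imidazole, CH2Cl2, 25 °C
Reagents that add atoms: tert‑butyldimethylsilyl chloride, CC(C)(C)[Si](C)(C)Cl
Why: standard silylation of a primary alcohol, which masks the hydroxyl for the organometallic step.

**Step 3**
Reactants: 5 ethyl (3R)‑4‑chloro‑3‑hydroxybutanoate
Product: 6 ethyl [(2R)‑oxiran‑2‑yl]acetate
Conditions: Ag2O, 1,2‑dimethoxyethane, 60 °C, dark
Reagents that add atoms: none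
Why: silver‑assisted intramolecular Williamson closure of the chlorohydrin under non‑basic conditions should avoid β‑elimination of the ester and leaves the stereocentre untouched.

**Step 4**
Reactants: 4 tert‑butyl{[(2Z)‑3‑iodobut‑2‑en‑1‑yl]oxy}dimethylsilane, 6 ethyl [(2R)‑oxiran‑2‑yl]acetate
Product: 9 ethyl (3S,5Z)‑7‑[(tert‑butyldimethylsilyl)oxy]‑3‑hydroxy‑5‑methylhept‑5‑enoate, via alkenyllithium 7 (not isolated), via alkenylmagnesium bromide 8 (not isolated)
Conditions: 4, t‑BuLi (2.1 equiv), Et2O, −78 °C; MgBr2·OEt2; then CuI (10 mol%), 6, THF, −40 °C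
Reagents that add atoms: none
Why: iodine–lithium exchange and transmetallation keep the alkene geometry, and copper‑catalysed Grignard opening of the terminal epoxide at its CH2 carbon (faster than addition to the ester at this temperature) should give the homoallylic alcohol with the C4 stereocentre unchanged.

**Step 5**
Reactants: 9 ethyl (3S,5Z)‑7‑[(tert‑butyldimethylsilyl)oxy]‑3‑hydroxy‑5‑methylhept‑5‑enoate
Product: 10 ethyl (3S,5Z)‑3,7‑bis[(tert‑butyldimethylsilyl)oxy]‑5‑methylhept‑5‑enoate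
Conditions: t‑BuMe2SiCl, imidazole, DMF, 25 °C
Reagents that add atoms: tert‑butyldimethylsilyl chloride, CC(C)(C)[Si](C)(C)Cl
Why: silylation of the secondary alcohol protects the future C4 oxygen as an ether that is a poor leaving group and a poor nucleophile in the later enolate and cation chemistry.

**Step 6**
Reactants: 10 ethyl (3S,5Z)‑3,7‑bis[(tert‑butyldimethylsilyl)oxy]‑5‑methylhept‑5‑enoate
Product: 12 (5S,7Z)‑5,9‑bis[(tert‑butyldimethylsilyl)oxy]‑2,7‑dimethylnon‑7‑en‑3‑one, via Weinreb amide 11 (not isolated)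
Conditions: MeONHMe·HCl (1.5 equiv), i‑PrMgCl (5 equiv), THF, −20 to 25 °C
Reagents that add atoms: isopropylmagnesium chloride, CC(C)[Mg]Cl
Why: the chloromagnesium amide converts the ester into the Weinreb amide and the excess Grignard reagent adds once to it through the stable chelate (Weinreb ketone synthesis); no stereocentre is touched.

**Step 7**
Reactants: 12 (5S,7Z)‑5,9‑bis[(tert‑butyldimethylsilyl)oxy]‑2,7‑dimethylnon‑7‑en‑3‑one
Product: 13 (5S,7Z)‑5‑[(tert‑butyldimethylsilyl)oxy]‑9‑hydroxy‑2,7‑dimethylnon‑7‑en‑3‑one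
Conditions: camphor‑10‑sulfonic acid (10 mol%), MeOH/CH2Cl2, 0 °C
Reagents that add atoms: none
Why: acid‑catalysed methanolysis should remove the unhindered primary allylic silyl ether much faster than the secondary one.

**Step 8**
Reactants: 13 (5S,7Z)‑5‑[(tert‑butyldimethylsilyl)oxy]‑9‑hydroxy‑2,7‑dimethylnon‑7‑en‑3‑one
Product: 14 (5S,7Z)‑9‑bromo‑5‑[(tert‑butyldimethylsilyl)oxy]‑2,7‑dimethylnon‑7‑en‑3‑one
Conditions: CBr4, PPh3, CH2Cl2, −20 °C
Reagents that add atoms: carbon tetrabromide, BrC(Br)(Br)Br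
Why: Appel bromination of the primary allylic alcohol by SN2 at low temperature should keep the (Z)‑alkene; the bromide is used crude.

**Step 9**
Reactants: 15 3‑chlorobutan‑2‑one, 16 sodium benzenesulfinate
Product: 17 3‑(phenylsulfonyl)butan‑2‑one (racemic)
Conditions: DMF, 25 °C
Reagents that add atoms: none
Why: S‑alkylation of the sulfinate by the activated α‑chloro ketone (SN2) gives the β‑keto sulfone.

**Step 10**
Reactants: 14 (5S,7Z)‑9‑bromo‑5‑[(tert‑butyldimethylsilyl)oxy]‑2,7‑dimethylnon‑7‑en‑3‑one, 17 3‑(phenylsulfonyl)butan‑2‑one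
Product: 18 (5Z,8S)‑8‑[(tert‑butyldimethylsilyl)oxy]‑3,6,11‑trimethyl‑3‑(phenylsulfonyl)dodec‑5‑ene‑2,10‑dione (both C3 epimers)
Conditions: K2CO3, DMF, 25 °C
Reagents that add atoms: none
Why: the soft β‑keto sulfone anion should C‑alkylate the primary allylic bromide by SN2, which joins all carbons of the target skeleton; the new quaternary centre is not stereocontrolled and need not be.

**Step 11**
Reactants: 18 (5Z,8S)‑8‑[(tert‑butyldimethylsilyl)oxy]‑3,6,11‑trimethyl‑3‑(phenylsulfonyl)dodec‑5‑ene‑2,10‑dione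
Product: 19 (3Z,5S,7Z)‑5‑[(tert‑butyldimethylsilyl)oxy]‑2,7,10‑trimethyl‑10‑(phenylsulfonyl)‑3,11‑bis[(triethylsilyl)oxy]dodeca‑3,7,11‑triene
Conditions: LiN(SiMe3)2 (2.6 equiv), Et3SiCl (3 equiv), THF, −78 °C (in situ trapping)
Reagents that add atoms: chlorotriethylsilane, CC[Si](Cl)(CC)CC
Why: kinetic enolisation with in situ silylation; the methyl ketone can enolise only toward its CH3 (the other α‑carbon is quaternary), the isopropyl ketone should be deprotonated at the less hindered CH2 that becomes C3a, and cold trapping suppresses β‑elimination of the silyloxy group, the (Z)‑enol ether being expected as the main isomer.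

**Step 12**
Reactants: 19 (3Z,5S,7Z)‑5‑[(tert‑butyldimethylsilyl)oxy]‑2,7,10‑trimethyl‑10‑(phenylsulfonyl)‑3,11‑bis[(triethylsilyl)oxy]dodeca‑3,7,11‑triene
Product: 22 (3R,3aS,4S,8aR)‑4‑[(tert‑butyldimethylsilyl)oxy]‑6,8a‑dimethyl‑3‑(propan‑2‑yl)‑3‑[(triethylsilyl)oxy]‑3,3a,4,5,8,8a‑hexahydroazulen‑1(2H)‑one, via 2‑siloxyallyl cation 20 (not isolated), via siloxycarbenium ion 21 (not isolated)
Conditions: TiCl4 (1.1 equiv), 2,6‑di‑tert‑butyl‑4‑methylpyridine (0.3 equiv), CH2Cl2 (0.005 M), −78 to −40 °C; then aq NaHCO3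
Reagents that add atoms: none
Why: Proposed new method: TiCl4 should ionise the tertiary allylic sulfone to the 2‑(triethylsilyloxy)allyl cation 20, whose tertiary terminus is attacked by the nucleophilic carbon of the tethered silyl enol ether to close the cycloheptene (7‑(enolexo)‑exo‑trig, bond C3a–C8a), and the siloxycarbenium ion 21 so formed is trapped by the new silyl enol ether in a Mukaiyama‑aldol closure of the cyclopentanone (5‑(enolendo)‑exo‑trig, bond C2–C3, the closure mode of all oxyallyl (3+2) annulations) with loss of the silyl group from the C1 oxygen. The closest known reactions are the Lewis‑acid‑mediated (3+2) cyclopentanone annulation of 2‑siloxyallyl cations with enol silyl ethers and the intramolecular (4+3) cycloaddition of 2‑alkoxyallyl cations released from allylic sulfones by TiCl4; neither has been used to close a seven‑membered ring through a tethered enol ether. C3a is set by the C4 stereocentre: A(1,3) strain with the cis substituent of the enol ether keeps the C4–H bond in the alkene plane, so the cation, which is delivered through C5, adds to the face anti to the silyloxy group. C8a is set in the same bond formation, the methyl group (the smallest substituent on the cationic terminus) taking the position gauche to both C3 and C4, which corresponds to the trans ring fusion. C3 is set in the aldol closure, where the isopropyl group of the siloxycarbenium ion turns away from C4 (the same result as suprafacial addition to the (Z)‑enol ether), so the siloxy group ends cis to the angular methyl. The step needs attack at the tertiary and not the primary cation terminus, and ring closure instead of proton loss or intermolecular capture: the five‑atom tether with its (Z)‑alkene makes seven‑membered closure at C8a the only low‑strain mode (the alternative is a nine‑membered ring), and high dilution with a proton scavenger is meant to suppress the other paths.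

**Step 13**
Reactants: 22 (3R,3aS,4S,8aR)‑4‑[(tert‑butyldimethylsilyl)oxy]‑6,8a‑dimethyl‑3‑(propan‑2‑yl)‑3‑[(triethylsilyl)oxy]‑3,3a,4,5,8,8a‑hexahydroazulen‑1(2H)‑one
Product: 23 (1R,3R,3aS,4S,8aR)‑4‑[(tert‑butyldimethylsilyl)oxy]‑6,8a‑dimethyl‑3‑(propan‑2‑yl)‑3‑[(triethylsilyl)oxy]‑1,2,3,3a,4,5,8,8a‑octahydroazulen‑1‑ol
Conditions: NaBH4, MeOH/THF, −20 °C
Reagents that add atoms: none
Why: hydride should add to the cyclopentanone face anti to the angular C8a methyl and the C3 silyloxy group (the face of C3a–H), as in the reduction of 17‑oxo steroids, which places the new C1 hydroxyl cis to the methyl group (1R) (substrate‑controlled borohydride reduction).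

**Step 14**
Reactants: 23 (1R,3R,3aS,4S,8aR)‑4‑[(tert‑butyldimethylsilyl)oxy]‑6,8a‑dimethyl‑3‑(propan‑2‑yl)‑3‑[(triethylsilyl)oxy]‑1,2,3,3a,4,5,8,8a‑octahydroazulen‑1‑ol, 24 angelic acid [(2Z)‑2‑methylbut‑2‑enoic acid]
Product: 26 (1R,3R,3aS,4S,8aR)‑4‑[(tert‑butyldimethylsilyl)oxy]‑6,8a‑dimethyl‑3‑(propan‑2‑yl)‑3‑[(triethylsilyl)oxy]‑1,2,3,3a,4,5,8,8a‑octahydroazulen‑1‑yl (2Z)‑2‑methylbut‑2‑enoate, via mixed anhydride 25 (not isolated)
Conditions: 24, 2,4,6‑trichlorobenzoyl chloride, Et3N, toluene, 25 °C; then 23, 80 °C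
Reagents that add atoms: none
Why: Yamaguchi‑type esterification through the preformed mixed anhydride, run without a nucleophilic catalyst, is the usual way to acylate a hindered secondary alcohol with angelic acid without Z to E isomerisation; C1 keeps its configuration.

**Step 15**
Reactants: 26 (1R,3R,3aS,4S,8aR)‑4‑[(tert‑butyldimethylsilyl)oxy]‑6,8a‑dimethyl‑3‑(propan‑2‑yl)‑3‑[(triethylsilyl)oxy]‑1,2,3,3a,4,5,8,8a‑octahydroazulen‑1‑yl (2Z)‑2‑methylbut‑2‑enoate
Product: 27 (1R,3R,3aS,4S,8aR)‑3,4‑dihydroxy‑6,8a‑dimethyl‑3‑(propan‑2‑yl)‑1,2,3,3a,4,5,8,8a‑octahydroazulen‑1‑yl (2Z)‑2‑methylbut‑2‑enoate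
Conditions: HF·pyridine, pyridine, THF, 0 to 25 °C
Reagents that add atoms: none
Why: buffered fluoride‑mediated desilylation should remove both silyl ethers and leave the angelate and the alkene untouched.

**Step 16**
Reactants: 27 (1R,3R,3aS,4S,8aR)‑3,4‑dihydroxy‑6,8a‑dimethyl‑3‑(propan‑2‑yl)‑1,2,3,3a,4,5,8,8a‑octahydroazulen‑1‑yl (2Z)‑2‑methylbut‑2‑enoate, 28 4‑(allyloxy)benzoic acid
Product: 29 (1R,3R,3aS,4S,8aR)‑3‑hydroxy‑6,8a‑dimethyl‑1‑{[(2Z)‑2‑methylbut‑2‑enoyl]oxy}‑3‑(propan‑2‑yl)‑1,2,3,3a,4,5,8,8a‑octahydroazulen‑4‑yl 4‑(allyloxy)benzoate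
Conditions: 28, N,N'‑dicyclohexylcarbodiimide, 4‑(dimethylamino)pyridine (10 mol%), CH2Cl2, 25 °C
Reagents that add atoms: none
Why: Steglich esterification should acylate the secondary C4 hydroxyl with retention while the hindered tertiary C3 hydroxyl stays free.

**Step 17**
Reactants: 29 (1R,3R,3aS,4S,8aR)‑3‑hydroxy‑6,8a‑dimethyl‑1‑{[(2Z)‑2‑methylbut‑2‑enoyl]oxy}‑3‑(propan‑2‑yl)‑1,2,3,3a,4,5,8,8a‑octahydroazulen‑4‑yl 4‑(allyloxy)benzoate
Product: 30 (1R,3R,3aS,4S,8aR)‑3‑hydroxy‑6,8a‑dimethyl‑1‑{[(2Z)‑2‑methylbut‑2‑enoyl]oxy}‑3‑(propan‑2‑yl)‑1,2,3,3a,4,5,8,8a‑octahydroazulen‑4‑yl 4‑hydroxybenzoate (target, CNP0188626.1)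
Conditions: Pd(PPh3)4 (5 mol%), morpholine, THF, 25 °C
Reagents that add atoms: none
Why: zerovalent palladium cleaves the aryl allyl ether through a π‑allyl complex that morpholine intercepts (Tsuji–Trost deallylation); neither ester is allylic and the angelate is a poor Michael acceptor, so both should survive.

**Compound list**
1 | but‑2‑yn‑1‑ol | CC#CCO | starting material
2 | sodium cyclic (Z)‑alkenylalanate from 1 | [Na+].CC1=CCO[Al-]1(OCCOC)OCCOC | intermediate
3 | (Z)‑3‑iodobut‑2‑en‑1‑ol | I/C(C)=C\CO | intermediate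
4 | tert‑butyl{[(2Z)‑3‑iodobut‑2‑en‑1‑yl]oxy}dimethylsilane | I/C(C)=C\CO[Si](C)(C)C(C)(C)C | intermediate
5 | ethyl (3R)‑4‑chloro‑3‑hydroxybutanoate | CCOC(=O)C[C@@H](O)CCl | starting material
6 | ethyl [(2R)‑oxiran‑2‑yl]acetate | CCOC(=O)C[C@@H]1CO1 | intermediate
7 | (Z)‑alkenyllithium from 4 | [Li]/C(C)=C\CO[Si](C)(C)C(C)(C)C | intermediate
8 | (Z)‑alkenylmagnesium bromide from 4 | Br[Mg]/C(C)=C\CO[Si](C)(C)C(C)(C)C | intermediate
9 | ethyl (3S,5Z)‑7‑[(tert‑butyldimethylsilyl)oxy]‑3‑hydroxy‑5‑methylhept‑5‑enoate | CCOC(=O)C[C@@H](O)C/C(C)=C\CO[Si](C)(C)C(C)(C)C | intermediate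
10 | ethyl (3S,5Z)‑3,7‑bis[(tert‑butyldimethylsilyl)oxy]‑5‑methylhept‑5‑enoate | CCOC(=O)C[C@@H](O[Si](C)(C)C(C)(C)C)C/C(C)=C\CO[Si](C)(C)C(C)(C)C | intermediate
11 | (3S,5Z)‑3,7‑bis[(tert‑butyldimethylsilyl)oxy]‑N‑methoxy‑N,5‑dimethylhept‑5‑enamide | CON(C)C(=O)C[C@@H](O[Si](C)(C)C(C)(C)C)C/C(C)=C\CO[Si](C)(C)C(C)(C)C | intermediate
12 | (5S,7Z)‑5,9‑bis[(tert‑butyldimethylsilyl)oxy]‑2,7‑dimethylnon‑7‑en‑3‑one | CC(C)C(=O)C[C@@H](O[Si](C)(C)C(C)(C)C)C/C(C)=C\CO[Si](C)(C)C(C)(C)C | intermediate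
13 | (5S,7Z)‑5‑[(tert‑butyldimethylsilyl)oxy]‑9‑hydroxy‑2,7‑dimethylnon‑7‑en‑3‑one | CC(C)C(=O)C[C@@H](O[Si](C)(C)C(C)(C)C)C/C(C)=C\CO | intermediate
14 | (5S,7Z)‑9‑bromo‑5‑[(tert‑butyldimethylsilyl)oxy]‑2,7‑dimethylnon‑7‑en‑3‑one | CC(C)C(=O)C[C@@H](O[Si](C)(C)C(C)(C)C)C/C(C)=C\CBr | intermediate
15 | 3‑chlorobutan‑2‑one (racemic) | CC(=O)C(C)Cl | starting material
16 | sodium benzenesulfinate | [Na+].[O-]S(=O)c1ccccc1 | starting material
17 | 3‑(phenylsulfonyl)butan‑2‑one (racemic) | CC(=O)C(C)S(=O)(=O)c1ccccc1 | intermediate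
18 | (5Z,8S)‑8‑[(tert‑butyldimethylsilyl)oxy]‑3,6,11‑trimethyl‑3‑(phenylsulfonyl)dodec‑5‑ene‑2,10‑dione (C3 epimers) | CC(C)C(=O)C[C@@H](O[Si](C)(C)C(C)(C)C)C/C(C)=C\CC(C)(C(C)=O)S(=O)(=O)c1ccccc1 | intermediate
19 | (3Z,5S,7Z)‑5‑[(tert‑butyldimethylsilyl)oxy]‑2,7,10‑trimethyl‑10‑(phenylsulfonyl)‑3,11‑bis[(triethylsilyl)oxy]dodeca‑3,7,11‑triene (C10 epimers) | CC(C)/C(O[Si](CC)(CC)CC)=C/[C@@H](O[Si](C)(C)C(C)(C)C)C/C(C)=C\CC(C)(C(=C)O[Si](CC)(CC)CC)S(=O)(=O)c1ccccc1 | intermediate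
20 | open‑chain 2‑(triethylsilyloxy)allyl cation from 19 | CC(C)/C(O[Si](CC)(CC)CC)=C/[C@@H](O[Si](C)(C)C(C)(C)C)C/C(C)=C\C[C+](C)C(=C)O[Si](CC)(CC)CC | intermediate
21 | cycloheptenyl siloxycarbenium ion (seven‑membered ring closed, C3 cationic) | CC(C)C(=[O+][Si](CC)(CC)CC)[C@@H]1[C@@H](O[Si](C)(C)C(C)(C)C)CC(C)=CC[C@@]1(C)C(=C)O[Si](CC)(CC)CC | intermediate
22 | (3R,3aS,4S,8aR)‑4‑[(tert‑butyldimethylsilyl)oxy]‑6,8a‑dimethyl‑3‑(propan‑2‑yl)‑3‑[(triethylsilyl)oxy]‑3,3a,4,5,8,8a‑hexahydroazulen‑1(2H)‑one | O=C1C[C@@](O[Si](CC)(CC)CC)(C(C)C)[C@@H]2[C@@H](O[Si](C)(C)C(C)(C)C)CC(C)=CC[C@]21C | intermediate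
23 | (1R,3R,3aS,4S,8aR)‑4‑[(tert‑butyldimethylsilyl)oxy]‑6,8a‑dimethyl‑3‑(propan‑2‑yl)‑3‑[(triethylsilyl)oxy]‑1,2,3,3a,4,5,8,8a‑octahydroazulen‑1‑ol | O[C@@H]1C[C@@](O[Si](CC)(CC)CC)(C(C)C)[C@@H]2[C@@H](O[Si](C)(C)C(C)(C)C)CC(C)=CC[C@]21C | intermediate
24 | angelic acid, (2Z)‑2‑methylbut‑2‑enoic acid | C/C=C(/C)C(=O)O | starting material
25 | (2Z)‑2‑methylbut‑2‑enoic 2,4,6‑trichlorobenzoic anhydride | C/C=C(/C)C(=O)OC(=O)c1c(Cl)cc(Cl)cc1Cl | intermediate
26 | (1R,3R,3aS,4S,8aR)‑4‑[(tert‑butyldimethylsilyl)oxy]‑6,8a‑dimethyl‑3‑(propan‑2‑yl)‑3‑[(triethylsilyl)oxy]‑1,2,3,3a,4,5,8,8a‑octahydroazulen‑1‑yl (2Z)‑2‑methylbut‑2‑enoate | C/C=C(/C)C(=O)O[C@@H]1C[C@@](O[Si](CC)(CC)CC)(C(C)C)[C@@H]2[C@@H](O[Si](C)(C)C(C)(C)C)CC(C)=CC[C@]21C | intermediate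
27 | (1R,3R,3aS,4S,8aR)‑3,4‑dihydroxy‑6,8a‑dimethyl‑3‑(propan‑2‑yl)‑1,2,3,3a,4,5,8,8a‑octahydroazulen‑1‑yl (2Z)‑2‑methylbut‑2‑enoate | C/C=C(/C)C(=O)O[C@@H]1C[C@@](O)(C(C)C)[C@@H]2[C@@H](O)CC(C)=CC[C@]21C | intermediate
28 | 4‑(allyloxy)benzoic acid | C=CCOc1ccc(cc1)C(=O)O | starting material
29 | (1R,3R,3aS,4S,8aR)‑3‑hydroxy‑6,8a‑dimethyl‑1‑{[(2Z)‑2‑methylbut‑2‑enoyl]oxy}‑3‑(propan‑2‑yl)‑1,2,3,3a,4,5,8,8a‑octahydroazulen‑4‑yl 4‑(allyloxy)benzoate | C/C=C(/C)C(=O)O[C@@H]1C[C@@](O)(C(C)C)[C@@H]2[C@@H](OC(=O)c3ccc(OCC=C)cc3)CC(C)=CC[C@]21C | intermediate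
30 | (1R,3R,3aS,4S,8aR)‑3‑hydroxy‑6,8a‑dimethyl‑1‑{[(2Z)‑2‑methylbut‑2‑enoyl]oxy}‑3‑(propan‑2‑yl)‑1,2,3,3a,4,5,8,8a‑octahydroazulen‑4‑yl 4‑hydroxybenzoate | C/C=C(/C)C(=O)O[C@@H]1C[C@@](O)(C(C)C)[C@@H]2[C@@H](OC(=O)c3ccc(O)cc3)CC(C)=CC[C@]21C | target

**Step count and risks**
Total step count: 17. Longest linear sequence: 15 steps (steps 1, 2, 4 to 8 and 10 to 17; steps 3 and 9 are side branches).

Steps most likely to fail:

1. Step 12 (Proposed new method). What may go wrong: the 2‑siloxyallyl cation may lose a proton to a siloxydiene or be captured between molecules before the seven‑membered ring closes, or the ring fusion may form without stereocontrol. Fallback with known reaction types, making the two bonds one after the other, from 18 back to 22: reductive desulfonylation of 18 with SmI2 (THF, −78 °C) and silylation of the regiodefined enolate (Me3SiCl, Et3N) would give the enol silane F1. Kinetic enolisation of its isopropyl ketone (LiN(SiMe3)2, Me3SiCl, −78 °C) would give the bis(enol silane) F2. Oxidative coupling of the two enol silanes with (NH4)2Ce(NO3)6 (NaHCO3, MeCN, −30 °C, high dilution) would form the C3a–C8a bond and give the cycloheptene diketone F3. Deprotonation of its methyl ketone (LiN(SiMe3)2, THF, −78 °C) and intramolecular aldol addition to the isopropyl ketone would close the five‑membered ring to the hydroxy ketone F4, and silylation (Et3SiOSO2CF3, 2,6‑lutidine) would return to 22.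

2. Step 14. What may go wrong: slow acylation of the neopentylic C1 alcohol, which gives the activated angelate time to isomerise from Z to E, or no conversion at all. Fallback from 23 back to 26, building the angelate on the molecule: 23 would be esterified with the unhindered 2‑[bis(2,2,2‑trifluoroethoxy)phosphoryl]propanoic acid (N,N'‑dicyclohexylcarbodiimide, 4‑(dimethylamino)pyridine) to the phosphonate ester F5, and Still–Gennari olefination of F5 with acetaldehyde (KN(SiMe3)2, 18‑crown‑6, THF, −78 °C) would give the (Z)‑2‑methylbut‑2‑enoate 26.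

3. Step 13. What may go wrong: poor facial selectivity of hydride addition, because the isopropyl group on C3 shields the face that the angular methyl leaves open. Fallback from 22 back to 23, with reagent control in place of substrate control: Corey–Bakshi–Shibata reduction with (S)‑2‑methyl‑CBS‑oxazaborolidine (cat.) and BH3·SMe2 (THF, −20 °C) distinguishes the quaternary C8a side from the C2 methylene side and should deliver the 1R alcohol 23 directly; this fallback makes no compound outside the list (none F0).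

**Further compounds**
F1 | step 12 | (5S,7Z)‑5‑[(tert‑butyldimethylsilyl)oxy]‑2,7,10‑trimethyl‑11‑[(trimethylsilyl)oxy]dodeca‑7,10‑dien‑3‑one | CC(C)C(=O)C[C@@H](O[Si](C)(C)C(C)(C)C)C/C(C)=C\CC(C)=C(C)O[Si](C)(C)C
F2 | step 12 | (3Z,5S,7Z)‑5‑[(tert‑butyldimethylsilyl)oxy]‑2,7,10‑trimethyl‑3,11‑bis[(trimethylsilyl)oxy]dodeca‑3,7,10‑triene | CC(C)/C(O[Si](C)(C)C)=C/[C@@H](O[Si](C)(C)C(C)(C)C)C/C(C)=C\CC(C)=C(C)O[Si](C)(C)C
F3 | step 12 | 1‑[(1S,2R,7S)‑2‑acetyl‑7‑[(tert‑butyldimethylsilyl)oxy]‑2,5‑dimethylcyclohept‑4‑en‑1‑yl]‑2‑methylpropan‑1‑one | CC(C)C(=O)[C@@H]1[C@@H](O[Si](C)(C)C(C)(C)C)CC(C)=CC[C@@]1(C)C(C)=O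
F4 | step 12 | (3R,3aS,4S,8aR)‑4‑[(tert‑butyldimethylsilyl)oxy]‑3‑hydroxy‑6,8a‑dimethyl‑3‑(propan‑2‑yl)‑3,3a,4,5,8,8a‑hexahydroazulen‑1(2H)‑one | O=C1C[C@@](O)(C(C)C)[C@@H]2[C@@H](O[Si](C)(C)C(C)(C)C)CC(C)=CC[C@]21C
F5 | step 14 | (1R,3R,3aS,4S,8aR)‑4‑[(tert‑butyldimethylsilyl)oxy]‑6,8a‑dimethyl‑3‑(propan‑2‑yl)‑3‑[(triethylsilyl)oxy]‑1,2,3,3a,4,5,8,8a‑octahydroazulen‑1‑yl 2‑[bis(2,2,2‑trifluoroethoxy)phosphoryl]propanoate | CC(C(=O)O[C@@H]1C[C@@](O[Si](CC)(CC)CC)(C(C)C)[C@@H]2[C@@H](O[Si](C)(C)C(C)(C)C)CC(C)=CC[C@]21C)P(=O)(OCC(F)(F)F)OCC(F)(F)F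
F0 | step 13 | none | none
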